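## The problem

Target 28 is a germacranolide: a ten-membered carbocycle (C1–C10) with a C1 ketone, a trans-4,5-epoxide, a butenolide fused through the C6 oxygen and the tetrasubstituted C7=C11 olefin, an angelate on the C8 oxygen and an acetate on C13. Five stereocentres must be set (4R,5R,6S,8S,10R): C4, C5 and C6 are contiguous, C6 and C8 carry cis oxygens on either side of the sp2 carbon C7, and C10 stands alone between C9H2 and the ketone. C6 can control the epoxide, because allylic 1,3-strain with the C15 methyl fixes its rotamer and an E-olefin in a ten-membered ring is open only on its outer face. C6 and C8 cannot relay to each other through C7, and C10 is α to the ketone, epimerisable and without a strong neighbour. The fragile parts are the trisubstituted epoxide (acid opens it and a transannular olefin or carbonyl then attacks C4), the angelate (Z to E isomerisation under nucleophilic catalysis), the 13-acetoxy butenolide (an allylic acetate on a Michael acceptor, open to SN2′ loss of acetate) and the medium ring itself, which is costly to close. The enabling feature is a hidden mirror plane: without the C1 oxygen and the epoxide oxygen, the array C1–C10(C14)=C9–C8(O)–C7(=C11)–C6(O)–C5=C4(C15)–C3, bridged by C2, is bisected by a plane through C2, C7 and C11 that exchanges C6 with C8, C4 with C10 and C12 with C13. The corresponding (4E,9E)-diene-6,8-diol 16 is meso and its two ring olefins are enantiotopic, so oxygen transfer to C4=C5 alone creates C4 and C5 and makes C6 and C8 stereogenic in the absolute sense.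

## Retrosynthesis

**C1 oxygen and C10–H (28 ⇒ 27 ⇒ 25).** The C9–H and C10–H bonds of 28 are cut back to enone 27 (conjugate reduction), and the C1=O bond of 27 back to the C1 methylene of olefin 25 (allylic C–H oxidation). An earlier oxidation is ruled out because C1 and C3 are equivalent until the epoxide is in place. Only in 25 are all oxygens acylated and C7=C11 part of an electron-poor butenolide, so that C9=C10 is the single electron-rich π system with a secondary allylic C–H. A hydrogen-abstraction method is preferred to a selenium-based ene oxidation (Riley oxidation), because ene reagents are retarded by the allylic ester at C8 and, in E-trisubstituted olefins of ten-membered rings, tend to oxidise the olefinic methyl group. 25 is simpler by one carbonyl and one stereocentre. The forward steps must select C1 over C14, reduce one enone among three conjugated carbonyl systems and deliver 10R.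

**Butenolide and acetate (25 ⇒ 24 ⇒ 23 ⇒ 21).** The acetate C–O bond and then the C12 oxidation level are removed: 25 comes from alcohol 24, 24 from aldehyde 23, and 23 from triol 21 by oxidative lactonisation, which forms C12=O and the O6–C12 ring bond. The lactone cannot be carried from the start, because C12 and C13 must be identical as long as the mirror plane exists. Raising both to the aldehyde level and letting the cis hydroxyl at C6 trap one of them differentiates them without a protecting group. 21 has no lactone, no acetate and two equivalent CH2OH groups. The forward sequence needs O8 acylated and O6 free before the oxidation, and a non-acidic unmasking of the C12/C13 hydroxyls, which is why they travel as silyl ethers.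

**Angelate (21 ⇒ 20 ⇒ 17 + 18).** The silyl ethers are put back (20) and the O8–acyl bond is cut to epoxy diol 17 and angelic acid 18. Esterifying here, and not at the end, uses the ester as the group that keeps O8 out of the lactonisation. The two secondary hydroxyls of 17 differ: O6–H is an epoxy alcohol, less nucleophilic and hydrogen-bonded to the oxirane oxygen, while O8–H is a doubly allylic alcohol. The forward step must turn this difference into site selectivity, without a nucleophilic catalyst, so that the Z geometry of the angelate survives. 17 is simpler by the five-carbon ester and one step away from a meso compound.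

**Epoxide (17 ⇒ 16).** Both C–O bonds of the oxirane are cut, which leads to meso diene-diol 16 and removes all four stereocentres of 17 in the absolute sense. Neighbouring cuts (a separate desymmetrisation of the diol followed by directed epoxidation, or epoxide closure from a halohydrin) need two operations for what one catalytic oxygen transfer can do. The forward reaction must choose one of two enantiotopic E-trisubstituted olefins (catalyst), attack it from the outer face (ring) and leave the tetrasubstituted C7=C11 olefin alone. The hydroxyls stay free: they are needed next, and the wanted threo epoxy alcohol is what peripheral attack on the rotamer with C6–H eclipsing the C15 methyl gives.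

**Ring (16 ⇒ 15 ⇒ 12 + 13).** The ring is opened at C1–C2 and C2–C3. C2 lies on the mirror plane, so a one-carbon linchpin, bis(phenylsulfonyl)methane 13, joins the two identical allylic termini of acyclic meso diol 12; the sulfonyl groups of macrocycle 15 are then removed. Cutting at C5–C6 or C8–C9 instead would create a carbinol stereocentre in the ring-closing step with no control over the cis relation. The ring to be formed is an (E,E)-cyclodeca-1,6-diene, one of the least strained ten-membered rings, and its closure creates no stereocentre. Asked for are attack at the primary allyl terminus, retention of the E geometry and dominance of the intramolecular second alkylation under dilution.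

**Carbinols and C5–C6/C8–C9 (12 ⇒ 10 ⇒ 9 ⇒ 7 + 3).** The two carbinol C–H bonds of 12 are cut to diketone 10, and its two alkenyl–carbonyl bonds to bis-Weinreb amide 7 and two equivalents of alkenyl iodide 3; the carbonates of 10 come from diol 9. Making the carbinols by reduction, and not by alkenyl addition at the aldehyde level, has a stereochemical reason. The second hydride can be delivered under chelation control syn to the first carbinol, which gives the meso diol, whereas 1,3-induction through C7 in an alkenyl addition would be weak. 7 is achiral and symmetric, and 3 carries the E geometry and the C14/C15 methyl groups. Asked for are clean mono-addition at each amide and high syn selectivity in the reduction.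

**Core and iodide (7 ⇒ 6 ⇒ 4 + 5; 3 ⇒ 1).** The C7=C11 double bond of malonate 6 (precursor of 7) is cut by a Knoevenagel disconnection to dimethyl malonate 4 (C6, C7, C8) and ketone 5 (C11, C12, C13). Iodide 3 is traced to propargyl alcohol 1 by methylalumination. A tetrasubstituted olefin with two identical pairs of substituents has no geometry to control, so condensation is the shortest access. Silyl ethers on 5 are chosen over a ketal so that the late unmasking beside the epoxide needs fluoride and not acid.

## Roads not taken

**Alternative 1:** The cut is the ring bond C5–C6, made by a vinylogous Mukaiyama aldol macrocyclisation. BF3·OEt2 activates the C5 aldehyde of open-chain silyloxyfuran A1, the furan attacks through its γ-carbon C6, the butenolide is regenerated and the ten-membered ring of A2 closes.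
- Merits: C1 (as a silyl ether), C8 and C10 are built on an open chain by standard acyclic methods, so neither a late C–H oxidation at C1 nor an uncertain protonation at C10 is needed. In these two respects this road is better than the chosen one. The butenolide with its C13 acetate also arrives complete.
- Weak points: the closure creates C5 and C6 in a macrocyclic transition state with no reliable model for either. The aldehyde is neopentylic (C4 is fully substituted), and a Lewis acid meets a tertiary silyl ether and an allylic acetate. A2 still needs its C4–O/C5–O pair turned into the trans epoxide by sulfonylation and displacement, which works from one C5 epimer only, plus oxidation at C1 and exchange of the C8 ether for the angelate. A1, with four stereocentres set one by one, is far longer to make than 16.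
- Comparison: against the advantage at C1 and C10 the chosen plan sets a ring closure that creates no stereocentre and one catalytic step for C4, C5, C6 and C8.

**Alternative 2:** The cut is the transannular bond C4–C8 of a hydroazulene. The C8 alkoxide of mesylate A3 undergoes a Grob fragmentation that breaks C4–C8, forms the C8 ketone and the E-C4=C5 olefin and releases the ten-membered ring of A4.
- Merits: fragmentation is stereospecific and strain-driven, arguably the most dependable ring-forming event of the four plans. C1 (as a ketal) and the C10 methyl are set on a rigid bicycle, again better than the late oxidation and protonation of the chosen plan.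
- Weak points: A3 carries five stereocentres and a tetrasubstituted alkylidene next to a tertiary alcohol and is a long enantioselective synthesis in itself. A4 has a ketone at C8 flanked by the cross-conjugated C7 alkylidene and an enolisable C9. C8 must therefore be reduced, and C4=C5 epoxidised, under macrocyclic substrate control alone, and the C1 ketal has to come off with acid once the epoxide is present.
- Comparison: the chosen plan cannot match the reliability of the fragmentation. It sets against it a much shorter route that stays achiral until step 9, oxygen at C6 and C8 in place as stereocentres, and absolute control by a catalyst instead of a chiral bicyclic precursor.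

**Alternative 3:** The cut is C3–C4, with C1–C6 of a six-membered ring broken in the forward sense. The potassium alkoxide of cyclohexanol A5 undergoes an acetylenic anionic oxy-Cope shift that expands the ring to cyclodecadienone A6, with a C6 ketone, a C4=C5 enone and a C1 enol ether.
- Merits: the ring forms quickly from a cyclohexane on which C8 and C10 are easy to set, and C1 arrives oxygenated, which is better than the chosen plan on this point.
- Weak points: A6 has a methylene at C7 and none of C11–C13, so the butenolide carbons must be attached on the macrocycle at a ketone α-carbon in competition with the vinylogous position. The C4=C5 geometry comes from protonation of an allenolate and is not secured. C6 must be reduced and the enone epoxidised nucleophilically, both under substrate control on a flexible ring. Hydrolysis of the enol ether exposes C10 to the same epimerisation question as in the chosen plan.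
- Comparison: the most functionalised sector would be built late and without external control. The chosen plan has C6, C7, C8 and C11–C13 from its second step and sets four stereocentres in one catalytic operation; it pays for this with the late C1 oxidation.

Key step: step 9

## Route

Remark: germacrane numbering (C1 ketone carbon, C4/C5 epoxide, C12/C13 on C11, C14 on C10, C15 on C4) is used for all intermediates; TBS = tert-butyldimethylsilyl.
Assumption: ketone 5 is taken as purchasable (otherwise one silylation from dihydroxyacetone).
Assumption: C10, α to the C1 ketone, is epimerisable, and the natural 10R epimer is taken to be the one favoured at equilibrium in the ring.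

Step 1
Reactants: 1 propargyl alcohol
Product: 3 (E)-3-iodo-2-methylprop-2-en-1-ol, via alkenylalane 2 (not isolated)
Conditions: Me3Al, Cp2ZrCl2 (25 mol%), CH2Cl2, 0 °C to rt; then I2, THF, −30 °C
Reagents that add atoms: trimethylaluminium C[Al](C)C; iodine II
Why: Negishi carboalumination: zirconium-catalysed syn addition of Me–Al across the alkyne of the aluminium alkoxide puts methyl on the internal carbon and aluminium on the terminus, and iodinolysis with retention gives the E-iodide that carries the future C14/C15 methyl and the E-olefin geometry.

Step 2
Reactants: 4 dimethyl malonate; 5 1,3-bis(tert-butyldimethylsilyloxy)propan-2-one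
Product: 6 dimethyl 2-[1,3-bis(tert-butyldimethylsilyloxy)propan-2-ylidene]malonate
Conditions: TiCl4, pyridine, THF, 0 °C to rt
Reagents that add atoms: none
Why: Knoevenagel condensation under TiCl4/pyridine activation, the standard way to condense malonates with ketones; the α,α′-dioxygenated ketone is electrophilic, and no olefin geometry arises because both olefin carbons bear identical pairs of substituents.

Step 3
Reactants: 6 dimethyl 2-[1,3-bis(tert-butyldimethylsilyloxy)propan-2-ylidene]malonate
Product: 7 bis-Weinreb amide N,N′-dimethoxy-N,N′-dimethyl-2-[1,3-bis(tert-butyldimethylsilyloxy)propan-2-ylidene]malonamide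
Conditions: MeNHOMe·HCl, i-PrMgCl, THF, −20 to 0 °C
Reagents that add atoms: N,O-dimethylhydroxylamine hydrochloride CNOC.Cl
Why: Aminolysis of both esters by the chloromagnesium amide (Weinreb amide formation); the fully substituted β-carbon shields the alkylidene from conjugate addition.

Step 4
Reactants: 7 bis-Weinreb amide; 3 (E)-3-iodo-2-methylprop-2-en-1-ol
Product: 9 (2E,7E)-1,9-dihydroxy-2,8-dimethyl-5-[1,3-bis(tert-butyldimethylsilyloxy)propan-2-ylidene]nona-2,7-diene-4,6-dione, via dilithio alkenyl alkoxide 8 (not isolated)
Conditions: 3 (2.4 equiv), n-BuLi then t-BuLi, Et2O, −78 °C; then 7, THF, −78 to −40 °C; aq. NH4Cl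
Reagents that add atoms: none
Why: Lithium–iodine exchange on the lithium alkoxide of 3 keeps the olefin geometry; each Weinreb amide accepts one alkenyllithium and the chelated tetrahedral intermediates hold until the quench, so the diketone is released only on work-up (Weinreb ketone synthesis) and forms C5–C6 and C8–C9.

Step 5
Reactants: 9 (2E,7E)-1,9-dihydroxy-2,8-dimethyl-5-[1,3-bis(tert-butyldimethylsilyloxy)propan-2-ylidene]nona-2,7-diene-4,6-dione
Product: 10 bis(methyl carbonate) of 9
Conditions: ClCO2Me, pyridine, CH2Cl2, 0 °C
Reagents that add atoms: methyl chloroformate COC(=O)Cl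
Why: Acylation of the two primary allylic alcohols, the only hydroxyl groups present, gives the leaving groups for the palladium step before any secondary hydroxyl exists.

Step 6
Reactants: 10 bis(methyl carbonate) of 9
Product: 12 meso (4R,6S)-diol bis(methyl carbonate), via racemic hydroxy enone 11 (not isolated)
Conditions: TiCl4, CH2Cl2, −78 °C; then BH3·pyridine, −78 °C; aq. NaHCO3
Reagents that add atoms: none
Why: Chelation-controlled reduction of a 1,3-diketone to the syn-1,3-diol (Narasaka–Prasad-type 1,3-induction): TiCl4 ties both carbonyl oxygens, the first hydride gives the titanium alkoxide of 11, whose six-membered chelate holds the C6 alkenyl group pseudo-axial (allylic 1,3-strain with the C12 methylene), and the second hydride adds anti to it, which gives the syn, that is meso, diol; carbonates, silyl ethers and olefins are left by borane–pyridine at −78 °C.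

Step 7
Reactants: 12 meso (4R,6S)-diol bis(methyl carbonate); 13 bis(phenylsulfonyl)methane
Product: 15 meso (4E,6R,8S,9E)-4,10-dimethyl-2,2-bis(phenylsulfonyl)-7-[1,3-bis(tert-butyldimethylsilyloxy)propan-2-ylidene]cyclodeca-4,9-diene-6,8-diol, via monoallylated bis-sulfone 14 (not isolated)
Conditions: Pd(PPh3)4 (10 mol%), THF, 60 °C, slow addition of 12 and 13 (final 2 mM)
Reagents that add atoms: none
Why: Twofold Tsuji–Trost allylic alkylation: each carbonate ionises to a π-allyl complex of divalent palladium, the methoxide set free deprotonates 13 and then 14, and the soft carbanion attacks the primary allyl terminus with retention of the E geometry; the second alkylation is intramolecular and closes an (E,E)-cyclodeca-1,6-diene, a nearly strain-free ten-membered ring, while dilution suppresses oligomers and the E-olefins keep the free C6/C8 hydroxyls from reaching the allyl termini.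

Step 8
Reactants: 15 meso macrocyclic bis-sulfone
Product: 16 meso (4E,6R,8S,9E)-4,10-dimethyl-7-[1,3-bis(tert-butyldimethylsilyloxy)propan-2-ylidene]cyclodeca-4,9-diene-6,8-diol
Conditions: Mg, MeOH/THF, rt to 40 °C
Reagents that add atoms: none
Why: Reductive desulfonylation by electron transfer from magnesium cleaves both C–S bonds of the geminal bis-sulfone in succession; allylic alcohols, silyl ethers and isolated olefins are not reduced.

Step 9
Reactants: 16 meso (4E,6R,8S,9E)-4,10-dimethyl-7-[1,3-bis(tert-butyldimethylsilyloxy)propan-2-ylidene]cyclodeca-4,9-diene-6,8-diol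
Product: 17 (4R,5R,6S,8S,9E)-4,5-epoxy-4,10-dimethyl-7-[1,3-bis(tert-butyldimethylsilyloxy)propan-2-ylidene]cyclodec-9-ene-6,8-diol
Conditions: D-fructose-derived Shi ketone (1,2:4,5-di-O-isopropylidene-β-D-erythro-2,3-hexodiulo-2,6-pyranose, 30 mol%), 2KHSO5·KHSO4·K2SO4, K2CO3, Bu4NHSO4, MeCN/CH2(OMe)2/aq. Na2B4O7–Na2EDTA (pH 10.5), 0 °C
Reagents that add atoms: potassium peroxymonosulfate [K+].[O-]S(=O)(=O)OO
Why: The ketone catalyst is oxidised by KHSO5 to a chiral dioxirane, which transfers one oxygen atom to the olefin through a concerted, spiro-oriented transition state (Shi epoxidation; the closest precedent is the desymmetrisation of meso dienes and the kinetic resolution of cyclic olefins with this catalyst). The oxirane is closed by a single intermolecular [2+1] oxygen-atom transfer in which both C–O bonds form on the same face, so the E geometry of C4=C5 becomes the trans epoxide. In the macrocycle each ring olefin stands roughly perpendicular to the mean ring plane with its ring neighbours on the inner face, so only the outer face is open, and allylic 1,3-strain between C6–H and the C15 methyl fixes the rotamer that places O6 on that outer side. The two outer faces are enantiotopic: the D-fructose-derived ketone, which gives R,R-epoxides from E-olefins, is matched with the outer face of C4=C5 (4R,5R) and mismatched with that of C9=C10. C4 and C5 are therefore set by the catalyst (which olefin) together with the ring (which face), and C6 and C8, defined only relative to each other in 16, become 6S and 8S because the catalyst has chosen the olefin next to C6. The step needs group selectivity (catalyst), diastereoface selectivity (peripheral attack, rotamer control) and chemoselectivity against C7=C11, which is tetrasubstituted, flanked by four allylic C–O bonds and buried. Any minor enantiomer of 17 carries the matched olefin and is consumed faster to the bis-epoxide, which should raise the enantiomeric purity of 17 at the cost of some material.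

Step 10
Reactants: 17 epoxy diol; 18 angelic acid
Product: 20 8-O-angelate of 17 (6-OH free), via mixed anhydride 19 (not isolated)
Conditions: 18 (0.95 equiv), 2,4,6-trichlorobenzoyl chloride, Et3N, toluene, rt; then 17, 60 °C
Reagents that add atoms: none
Why: Yamaguchi esterification without nucleophilic catalyst, which avoids angelate to tiglate isomerisation; O8–H, a doubly allylic alcohol, is more nucleophilic than O6–H, which is inductively deactivated and hydrogen-bonded to the oxirane oxygen, and the O8 ester is also the more stable monoester, so a slight deficit of 19 should give the 8-O-angelate.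

Step 11
Reactants: 20 8-O-angelate of 17
Product: 21 (4R,5R,6S,8S)-8-angeloyloxy-4,5-epoxygermacra-7(11),9-diene-6,12,13-triol
Conditions: HF·pyridine, pyridine, THF, 0 °C to rt
Reagents that add atoms: none
Why: Fluoride cleavage of the two primary silyl ethers; buffered HF·pyridine is not basic enough for acyl migration or Payne rearrangement and not acidic enough to open the epoxide toward the transannular olefin.

Step 12
Reactants: 21 (4R,5R,6S,8S)-8-angeloyloxy-4,5-epoxygermacra-7(11),9-diene-6,12,13-triol
Product: 23 (4R,5R,6S,8S)-8-angeloyloxy-4,5-epoxy-13-oxogermacra-7(11),9-dien-12,6-olide, via lactol aldehyde 22 (not isolated)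
Conditions: TEMPO (20 mol%), PhI(OAc)2 (3.5 equiv), CH2Cl2, rt
Reagents that add atoms: none
Why: Oxoammonium oxidation of primary alcohols: both allylic CH2OH groups go to aldehydes, the C12 aldehyde is trapped by the cis O6–H as lactol 22 and oxidised on to the lactone (oxidative lactonisation of a Z-2-ene-1,4-diol), while the C13 aldehyde, whose neighbour O8 is acylated, cannot cyclise and remains.

Step 13
Reactants: 23 (4R,5R,6S,8S)-8-angeloyloxy-4,5-epoxy-13-oxogermacra-7(11),9-dien-12,6-olide
Product: 24 (4R,5R,6S,8S)-8-angeloyloxy-4,5-epoxy-13-hydroxygermacra-7(11),9-dien-12,6-olide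
Conditions: NaBH4, CeCl3·7H2O, MeOH/CH2Cl2, −78 °C
Reagents that add atoms: none
Why: Luche reduction: 1,2-selective hydride addition to the very electrophilic aldehyde at low temperature; lactone, esters and epoxide are inert, and the fully substituted β-carbon C7 blocks conjugate addition.

Step 14
Reactants: 24 (4R,5R,6S,8S)-8-angeloyloxy-4,5-epoxy-13-hydroxygermacra-7(11),9-dien-12,6-olide
Product: 25 (4R,5R,6S,8S)-13-acetoxy-8-angeloyloxy-4,5-epoxygermacra-7(11),9-dien-12,6-olide
Conditions: Ac2O, pyridine, CH2Cl2, 0 °C
Reagents that add atoms: acetic anhydride CC(=O)OC(C)=O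
Why: Acetylation of the only free hydroxyl, a primary allylic alcohol; no DMAP is used, so the angelate is not isomerised.

Step 15
Reactants: 25 (4R,5R,6S,8S)-13-acetoxy-8-angeloyloxy-4,5-epoxygermacra-7(11),9-dien-12,6-olide
Product: 27 (4R,5R,6S,8S,9E)-13-acetoxy-8-angeloyloxy-4,5-epoxy-1-oxogermacra-7(11),9-dien-12,6-olide, via allylic tert-butyl peroxide 26 (not isolated)
Conditions: Rh2(cap)4 (dirhodium tetracaprolactamate, 1 mol%), t-BuOOH (70% aq.), NaHCO3, 1,2-dichloroethane, 40 °C
Reagents that add atoms: tert-butyl hydroperoxide CC(C)(C)OO
Why: Allylic C–H oxidation by tert-butylperoxyl radicals generated on Rh2(cap)4: abstraction of the secondary allylic C1–H is favoured over the C14 methyl, the allyl radical is trapped at C1 (C9 is shielded by the C8 acyloxy group) to give 26, which loses tert-butanol to the enone; all other allylic C–H bonds sit on electron-poor π systems or on acyloxy-bearing carbons whose C–H bonds are held near the olefin planes by allylic strain.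

Step 16
Reactants: 27 (4R,5R,6S,8S,9E)-13-acetoxy-8-angeloyloxy-4,5-epoxy-1-oxogermacra-7(11),9-dien-12,6-olide
Product: 28 (4R,5R,6S,8S,10R)-13-acetoxy-8-angeloyloxy-4,5-epoxy-1-oxogermacr-7(11)-en-12,6-olide (target)
Conditions: [(Ph3P)CuH]6, toluene, H2O (2 equiv), rt; aq. NH4Cl
Reagents that add atoms: none
Why: Conjugate reduction with [(Ph3P)CuH]6: hydride adds to C9, the β-carbon of the only β-monosubstituted enone, and the copper enolate is protonated at C10 by water; the fully β-substituted butenolide and the α,β-disubstituted angelate react far more slowly, and C10, α to the ketone, can settle to the 10R epimer assumed to be favoured.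

## Compound list

1 | propargyl alcohol | C#CCO | starting material
2 | (E)-dimethyl[3-(dimethylalumanyloxy)-2-methylprop-1-enyl]alane | C[Al](C)OC/C(C)=C/[Al](C)C | intermediate (not isolated)
3 | (E)-3-iodo-2-methylprop-2-en-1-ol | OC/C(C)=C/I | intermediate
4 | dimethyl malonate | COC(=O)CC(=O)OC | starting material
5 | 1,3-bis(tert-butyldimethylsilyloxy)propan-2-one | CC(C)(C)[Si](C)(C)OCC(=O)CO[Si](C)(C)C(C)(C)C | starting material
6 | dimethyl 2-[1,3-bis(tert-butyldimethylsilyloxy)propan-2-ylidene]malonate | COC(=O)C(C(=O)OC)=C(CO[Si](C)(C)C(C)(C)C)CO[Si](C)(C)C(C)(C)C | intermediate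
7 | N,N′-dimethoxy-N,N′-dimethyl-2-[1,3-bis(tert-butyldimethylsilyloxy)propan-2-ylidene]malonamide | CON(C)C(=O)C(C(=O)N(C)OC)=C(CO[Si](C)(C)C(C)(C)C)CO[Si](C)(C)C(C)(C)C | intermediate
8 | lithium (E)-3-lithio-2-methylprop-2-en-1-olate | [Li]OC/C(C)=C/[Li] | intermediate (not isolated)
9 | (2E,7E)-1,9-dihydroxy-2,8-dimethyl-5-[1,3-bis(tert-butyldimethylsilyloxy)propan-2-ylidene]nona-2,7-diene-4,6-dione | OC/C(C)=C/C(=O)C(C(=O)/C=C(C)/CO)=C(CO[Si](C)(C)C(C)(C)C)CO[Si](C)(C)C(C)(C)C | intermediate
10 | bis(methyl carbonate) of 9 | COC(=O)OC/C(C)=C/C(=O)C(C(=O)/C=C(C)/COC(=O)OC)=C(CO[Si](C)(C)C(C)(C)C)CO[Si](C)(C)C(C)(C)C | intermediate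
11 | mono-reduced hydroxy enone of 10 (racemic) | COC(=O)OC/C(C)=C/C(O)C(C(=O)/C=C(C)/COC(=O)OC)=C(CO[Si](C)(C)C(C)(C)C)CO[Si](C)(C)C(C)(C)C | intermediate (not isolated)
12 | meso (2E,4R,6S,7E)-4,6-dihydroxy-2,8-dimethyl-5-[1,3-bis(tert-butyldimethylsilyloxy)propan-2-ylidene]nona-2,7-diene-1,9-diyl bis(methyl carbonate) | COC(=O)OC/C(C)=C/[C@@H](O)C([C@@H](O)/C=C(C)/COC(=O)OC)=C(CO[Si](C)(C)C(C)(C)C)CO[Si](C)(C)C(C)(C)C | intermediate
13 | bis(phenylsulfonyl)methane | O=S(=O)(CS(=O)(=O)c1ccccc1)c1ccccc1 | starting material
14 | monoallylation product: 12 with one OCO2Me replaced by CH(SO2Ph)2 (racemic; one enantiomer drawn) | COC(=O)OC/C(C)=C/[C@@H](O)C([C@@H](O)/C=C(C)/CC(S(=O)(=O)c1ccccc1)S(=O)(=O)c1ccccc1)=C(CO[Si](C)(C)C(C)(C)C)CO[Si](C)(C)C(C)(C)C | intermediate (not isolated)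
15 | meso (4E,6R,8S,9E)-4,10-dimethyl-2,2-bis(phenylsulfonyl)-7-[1,3-bis(tert-butyldimethylsilyloxy)propan-2-ylidene]cyclodeca-4,9-diene-6,8-diol | O[C@H]1/C=C(C)/CC(S(=O)(=O)c2ccccc2)(S(=O)(=O)c2ccccc2)C/C(C)=C/[C@@H](O)C1=C(CO[Si](C)(C)C(C)(C)C)CO[Si](C)(C)C(C)(C)C | intermediate
16 | meso (4E,6R,8S,9E)-4,10-dimethyl-7-[1,3-bis(tert-butyldimethylsilyloxy)propan-2-ylidene]cyclodeca-4,9-diene-6,8-diol | O[C@H]1/C=C(C)/CCC/C(C)=C/[C@@H](O)C1=C(CO[Si](C)(C)C(C)(C)C)CO[Si](C)(C)C(C)(C)C | intermediate
17 | (4R,5R,6S,8S,9E)-4,5-epoxy-4,10-dimethyl-7-[1,3-bis(tert-butyldimethylsilyloxy)propan-2-ylidene]cyclodec-9-ene-6,8-diol | O[C@H]1/C=C(C)/CCC[C@@]2(C)O[C@@H]2[C@@H](O)C1=C(CO[Si](C)(C)C(C)(C)C)CO[Si](C)(C)C(C)(C)C | intermediate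
18 | angelic acid, (Z)-2-methylbut-2-enoic acid | C/C=C(/C)C(=O)O | starting material
19 | angelic 2,4,6-trichlorobenzoic anhydride | C/C=C(/C)C(=O)OC(=O)c1c(Cl)cc(Cl)cc1Cl | intermediate (not isolated)
20 | 8-O-angelate of 17 | C/C=C(/C)C(=O)O[C@H]1/C=C(C)/CCC[C@@]2(C)O[C@@H]2[C@@H](O)C1=C(CO[Si](C)(C)C(C)(C)C)CO[Si](C)(C)C(C)(C)C | intermediate
21 | (4R,5R,6S,8S)-8-angeloyloxy-4,5-epoxygermacra-7(11),9-diene-6,12,13-triol | C/C=C(/C)C(=O)O[C@H]1/C=C(C)/CCC[C@@]2(C)O[C@@H]2[C@@H](O)C1=C(CO)CO | intermediate
22 | 12,6-lactol 13-aldehyde of 21 (lactol carbon undefined) | C/C=C(/C)C(=O)O[C@H]1/C=C(C)/CCC[C@@]2(C)O[C@@H]2[C@H]2OC(O)C(C=O)=C12 | intermediate (not isolated)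
23 | (4R,5R,6S,8S)-8-angeloyloxy-4,5-epoxy-13-oxogermacra-7(11),9-dien-12,6-olide | C/C=C(/C)C(=O)O[C@H]1/C=C(C)/CCC[C@@]2(C)O[C@@H]2[C@H]2OC(=O)C(C=O)=C12 | intermediate
24 | (4R,5R,6S,8S)-8-angeloyloxy-4,5-epoxy-13-hydroxygermacra-7(11),9-dien-12,6-olide | C/C=C(/C)C(=O)O[C@H]1/C=C(C)/CCC[C@@]2(C)O[C@@H]2[C@H]2OC(=O)C(CO)=C12 | intermediate
25 | (4R,5R,6S,8S)-13-acetoxy-8-angeloyloxy-4,5-epoxygermacra-7(11),9-dien-12,6-olide | C/C=C(/C)C(=O)O[C@H]1/C=C(C)/CCC[C@@]2(C)O[C@@H]2[C@H]2OC(=O)C(COC(C)=O)=C12 | intermediate
26 | 1-(tert-butylperoxy) derivative of 25 (C1 undefined) | C/C=C(/C)C(=O)O[C@H]1/C=C(C)/C(OOC(C)(C)C)CC[C@@]2(C)O[C@@H]2[C@H]2OC(=O)C(COC(C)=O)=C12 | intermediate (not isolated)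
27 | (4R,5R,6S,8S,9E)-13-acetoxy-8-angeloyloxy-4,5-epoxy-1-oxogermacra-7(11),9-dien-12,6-olide | C/C=C(/C)C(=O)O[C@H]1/C=C(C)/C(=O)CC[C@@]2(C)O[C@@H]2[C@H]2OC(=O)C(COC(C)=O)=C12 | intermediate
28 | (4R,5R,6S,8S,10R)-13-acetoxy-8-angeloyloxy-4,5-epoxy-1-oxogermacr-7(11)-en-12,6-olide | C/C=C(/C)C(=O)O[C@H]1C[C@@H](C)C(=O)CC[C@@]2(C)O[C@@H]2[C@H]2OC(=O)C(COC(C)=O)=C12 | target

## Step count and least certain steps

Total: 16 steps. Longest linear sequence: 15 steps (from 4 or 5 to 28, steps 2–16); step 1 is a one-step branch.

**Step 9 (key step).** What may go wrong: insufficient discrimination between the two enantiotopic olefins, over-epoxidation of 17 at C9=C10, or loss of facial control if the rotamer with the C6 oxygen eclipsing C15 is populated. The fallback sets out from 16 and comes back at 17. It is a hydroxyl-directed epoxidation with VO(O-i-Pr)3, a chiral bishydroxamic acid ligand and cumene hydroperoxide in toluene at 0 °C. The oxidant is delivered within a vanadium alkoxide of one carbinol, the ligand decides which carbinol reacts, and for an allylic alcohol with a cis substituent on the olefin the directed pathway gives the same threo epoxy alcohol. The approach changes from recognition of the olefin face to recognition of the carbinol; it makes no new compound (F0).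

**Step 15.** What may go wrong: hydrogen abstraction at the C14 methyl instead of C1, trapping of the allyl radical at C9, attack at the acyloxy-bearing carbons C6 and C8, or nucleophilic epoxidation of the enone once formed. The fallback sets out from 25 and comes back at 27 by a pericyclic route in two operations. Riley oxidation with catalytic SeO2 and t-BuOOH in CH2Cl2 (ene reaction, then [2,3]-sigmatropic shift) gives the C1 allylic alcohol F1, and Dess–Martin oxidation of F1 gives 27. The ene pathway depends on the alignment of the allylic C–H bond in the ring conformer and not on C–H bond strength, so the two methods fail for different reasons; its own bias toward the methyl group in such rings is the reason it is not the first choice.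

**Step 16.** What may go wrong: poor facial selectivity in the protonation at C10, an equilibrium that does not favour 10R, or SN2′ loss of acetate from the butenolide under hydride.

**Step 10.** What may go wrong: low site selectivity between O6 and O8, bis-acylation, or acyl migration between the 1,3-related oxygens. The fallback sets out from 17 and comes back at 21. Catalyst-controlled silylation of O6 (Et3SiCl, i-Pr2NEt, a chiral N-methylimidazole amino-acid catalyst of the type used to desymmetrise 1,3-diols, either antipode) gives the 6-O-triethylsilyl ether F2. Exhaustive Yamaguchi esterification of the remaining O8–H with 18 gives the 6-O-triethylsilyl 8-O-angelate F3. The conditions of step 11 then remove the triethylsilyl group together with the two primary silyl ethers and give 21.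

**Step 7.** What may go wrong: oligomerisation in the two-component ring closure, or β-hydride elimination of the π-allyl intermediates to dienes. The fallback sets out from 9 and comes back at 15. Appel bromination (CBr4, PPh3, CH2Cl2) gives the bis(allylic bromide) diketone F4, and chelation-controlled reduction as in step 6 gives the meso diol dibromide F5. Double SN2 alkylation of 13 with F5 (Cs2CO3, DMF, high dilution) gives 15. No metal π-allyl is involved, and the E geometry keeps O6 and O8 from displacing the bromides intramolecularly.

**Step 6.** What may go wrong: loss of syn selectivity if the twisted diketone does not chelate, or cleavage of silyl ethers by TiCl4. The fallback sets out from 10 and comes back at 15: the ring is closed first and the carbonyls are reduced in the ring. Tsuji–Trost alkylation of 13 with 10 under the conditions of step 7 gives the macrocyclic diketone F6. Luche reduction (NaBH4, CeCl3·7H2O, MeOH, −78 °C) then gives 15, because hydride can reach each carbonyl only from the ring periphery and a mirror-symmetric conformer leads to the cis diol.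

## Further compounds

F0 | step 9 | none | none
F1 | step 15 | 1-hydroxy derivative of 25 (C1 allylic alcohol, C1 undefined) | C/C=C(/C)C(=O)O[C@H]1/C=C(C)/C(O)CC[C@@]2(C)O[C@@H]2[C@H]2OC(=O)C(COC(C)=O)=C12
F2 | step 10 | 6-O-triethylsilyl ether of 17 | O[C@H]1/C=C(C)/CCC[C@@]2(C)O[C@@H]2[C@@H](O[Si](CC)(CC)CC)C1=C(CO[Si](C)(C)C(C)(C)C)CO[Si](C)(C)C(C)(C)C
F3 | step 10 | 6-O-triethylsilyl 8-O-angelate of 17 | C/C=C(/C)C(=O)O[C@H]1/C=C(C)/CCC[C@@]2(C)O[C@@H]2[C@@H](O[Si](CC)(CC)CC)C1=C(CO[Si](C)(C)C(C)(C)C)CO[Si](C)(C)C(C)(C)C
F4 | step 7 | (2E,7E)-1,9-dibromo-2,8-dimethyl-5-[1,3-bis(tert-butyldimethylsilyloxy)propan-2-ylidene]nona-2,7-diene-4,6-dione | BrC/C(C)=C/C(=O)C(C(=O)/C=C(C)/CBr)=C(CO[Si](C)(C)C(C)(C)C)CO[Si](C)(C)C(C)(C)C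
F5 | step 7 | meso (2E,4R,6S,7E)-1,9-dibromo-2,8-dimethyl-5-[1,3-bis(tert-butyldimethylsilyloxy)propan-2-ylidene]nona-2,7-diene-4,6-diol | BrC/C(C)=C/[C@@H](O)C([C@@H](O)/C=C(C)/CBr)=C(CO[Si](C)(C)C(C)(C)C)CO[Si](C)(C)C(C)(C)C
F6 | step 6 | (4E,9E)-4,10-dimethyl-2,2-bis(phenylsulfonyl)-7-[1,3-bis(tert-butyldimethylsilyloxy)propan-2-ylidene]cyclodeca-4,9-diene-6,8-dione | O=C1/C=C(C)/CC(S(=O)(=O)c2ccccc2)(S(=O)(=O)c2ccccc2)C/C(C)=C/C(=O)C1=C(CO[Si](C)(C)C(C)(C)C)CO[Si](C)(C)C(C)(C)C
A1 | alternative 1 | open-chain C5 aldehyde with 2-(triisopropylsilyloxy)furan terminus (C4 triethylsilyl ether, C1 TBS ether, C8 PMB ether) | COc1ccc(CO[C@@H](C[C@@H](C)[C@H](O[Si](C)(C)C(C)(C)C)CC[C@@](C)(O[Si](CC)(CC)CC)C=O)c2coc(O[Si](C(C)C)(C(C)C)C(C)C)c2COC(C)=O)cc1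
A2 | alternative 1 | ten-membered 5-hydroxy butenolide (C4 triethylsilyl ether) | COc1ccc(CO[C@H]2C[C@@H](C)[C@H](O[Si](C)(C)C(C)(C)C)CC[C@@](C)(O[Si](CC)(CC)CC)[C@@H](O)[C@H]3OC(=O)C(COC(C)=O)=C23)cc1
A3 | alternative 2 | hydroazulene (bicyclo[5.3.0]decane) C8 tertiary alcohol C5 mesylate with C1 dioxolane and C7 dioxanylidene | O[C@@]12C[C@@H](C)C3(OCCO3)CC[C@]1(C)[C@@H](OS(C)(=O)=O)[C@@H](O[Si](C)(C)C(C)(C)C)C2=C1COC(C)(C)OC1
A4 | alternative 2 | E-cyclodec-4-en-8-one with cross-conjugated C7 alkylidene | O=C1C[C@@H](C)C2(OCCO2)CC/C(C)=C/[C@@H](O[Si](C)(C)C(C)(C)C)C1=C1COC(C)(C)OC1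
A5 | alternative 3 | 2-methoxy-3-methyl-1-(prop-1-ynyl)-5-(tert-butyldimethylsilyloxy)-2-vinylcyclohexan-1-ol | CC(C)(C)[Si](C)(C)O[C@H]1C[C@@H](C)[C@@](OC)(C=C)[C@](O)(C#CC)C1
A6 | alternative 3 | 1-methoxy-4,10-dimethyl-8-(tert-butyldimethylsilyloxy)cyclodeca-1,4-dien-6-one | CC(C)(C)[Si](C)(C)O[C@H]1C[C@@H](C)/C(OC)=C/C/C(C)=C/C(=O)C1
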